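- delta: solid substrate 1.5 M; gas phase 200 mM (held); protic impurity 0.68 M; run made earlier
- flask: solid substrate 1.5 M; gas phase 200 mM (held); protic impurity 0.450 M; time 10 d
delta run (percent of the solid substrate charged)

| time / h | target / % | solid substrate / % |
|---|---|---|
| 4.00 | 0 | 99.5 |
| 12.0 | 0.6 | 96.7 |
| 20.0 | 1.6 | 95.8 |
| 30.0 | 2.7 | 93.5 |
| 50.0 | 4.4 | 88.6 |

(readings scatter by 0.3 percentage points)
- solid, in amounts per volume of the solution: solid substrate
- what was read earlier has a scatter of 0.3 percentage points, one standard deviation
- at the start none of the gas phase is in solution
- at the start none of the solid substrate is in solution
- no earlier run changes the charge of protic impurity; that part of a forecast is a guess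
- the target standing at 10 d, as a percentage of the solid substrate charged
- concentration of dissolved gas in solution at 5.0 d, in percent of saturation
- the change that raises the amount of target at 10 d, in percent of the solid substrate charged most ("none" if none brings more than 2 percentage points) (south-west / north-east / east / west / none)
- amount of target at 10 d, in percent of the solid substrate charged, after east
- south-west: doubling the saturation concentration of gas phase, all else as stated
- north-east: doubling the dissolution coefficient of the solid substrate, all else as stated
- east: doubling the solubility of the solid substrate, all else as stated
- west: doubling the transfer coefficient of the gas phase, all else as stated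

- At late times in the delta run, the fraction of solid substrate left falls from 96.7% at 12.0 h to 88.6% at 50.0 h. That is 0.0512 d⁻¹ as a fraction of the charge, a zero-order loss as read, so you can work with what is left and run the line on.
- Over that stretch of the delta run, the target rises from 0.6% to 4.4%. I skip the first reading, where the target stands at 0%. Each unit of solid substrate lost therefore yields 0.469 of target: call this the target share of the loss.
- Run on to 10 d, the line leaves 48.1% in the new flask, and the target share turns the further loss into 23.4% of target.
- Objection: the solid substrate readings cancel when slope and share are multiplied, so that figure hangs on the two target readings. Their scatter, carried forward, moves it by about 2.3 percentage points, which I can live with.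
- Objection: the solid substrate might run out on the way. On the line it doesn't: the line still ends at 48.1%.
- Objection: the delta run held 0.68 M of protic impurity and the new flask holds 0.450 M. No run tests this, so keeping the slope and share is a guess.
- My reckoning reaches the target and no further. The forecast gives 24% of target, dissolved gas at 94% of saturation at 5.0 d, south-west as the best change and 38% of target after east, and its target figure rests on “Target at about 0.10 %/h over 233 h gives about 24%”, whereas mine starts from the last reading and gives 23.4%.
- The new flask gives 22.9% of target with 46.0% of solid substrate left at 10 d, and dissolved gas at 41.9% of saturation at 5.0 d. The best change is east, which gains 19 points against 17 points for north-east, 6.6 points for south-west and 3.7 points for west, and brings the target to 42.4%.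

    2 dissolved gas → homo dimer (k = 1.80 M⁻¹ h⁻¹)
    starting material + protic impurity → quenched substrate (k = 0.0670 M⁻¹ h⁻¹)
    starting material → side product (k = 0.240 h⁻¹)
    gas phase ⇌ dissolved gas, rate k4*(csat - [dissolved gas]) (kL = 0.230 h⁻¹)
    solid substrate ⇌ starting material, rate k5*(cs5 - [starting material]) while solid is left; crystals form when [starting material] > cs5 (solubility = 0.0510 M, k = 0.0770 h⁻¹)
    starting material + dissolved gas → target (k = 2.40 M⁻¹ h⁻¹)

- Now take the neighbouring flask with 2.5 M of solid substrate. Suppose the same amount leaves per volume: each fraction lost or made is then multiplied by 0.600, so 68.9% stays, and the target share gives 14.0% of target. That neighbouring flask stands at 68% of its solid substrate still there, solid or dissolved, and 13.7% of target.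

The runs stem from a simulated flask from invented constants; the scatter is artificial.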